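## Structural features

The target is a fully substituted furan-2(5H)-one (ring atoms O1, C2 to C5; C6 is the exocyclic benzylidene carbon and C7 the carbinol carbon). C3 carries C7, a secondary alcohol that also bears ring A (3,5-dibromo-4-methoxyphenyl); C4 carries ring B (3-bromo-4-hydroxyphenyl); C5 is joined by a (Z)-double bond to C6, which bears ring C (3-bromo-4-hydroxyphenyl) on the side of O1. C7 is the only stereocentre: it is (S), has no stereogenic neighbour, and is both benzylic and allylic, so it ionises easily under acid. The (Z)-ylidene butenolide is a cross-conjugated acceptor that hydroxide, alkoxides and amines can open or attack, and the four aryl bromides exclude hydrogenolysis, aryllithium chemistry and hot zerovalent palladium late in the route. The ring A methyl ether must stay, so the two phenols cannot be carried as methyl ethers. The real difficulties are the crowding at C4 between the C3 side chain and the benzylidene, the need to tell the constitutionally identical rings B and C apart, and absolute control at C7 between two sp2 substituents. Ring B is bonded to C4 through the carbon para to its oxygen and has its bromine ortho to that oxygen. The key step uses this: the six ring B carbons are grown from a two-carbon ethynyl group on C4 and a four-carbon 1,3-dioxygenated diene, which leaves one free phenol to direct the last bromine.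

## Logic of the disconnections

**19 from 18.** Cut: the O–H bond of the ring C phenol, replaced by O–Si. The silyl ether is the only difference between rings B and C that the route can use, so it is kept to the end. The forward step must remove silicon without a base that opens the lactone and without an acid that ionises C7.

**18 from 17.** Cut: the C7–H bond, giving the C7 ketone. The carbonyl is needed earlier as an activating group, and a planar ketone postpones the only stereocentre to one reagent-controlled step. The demand is face selection between two sp2 substituents that differ mainly in bulk and twist.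

**17 from 16.** Cut: the ring B C–Br bond. Without it ring B is a plain 4-hydroxyphenyl group, which a symmetrical oxygenated diene can supply. The forward bromination must stop at one bromine and must choose the free phenol over silylated ring C.

**16 from 13 and 14 (through 15).** Cut: two ring B bonds, C1'–C6' and C2'–C3' (C1' is the carbon on C4). This removes the aryl group from the most hindered carbon and replaces it by a linear alkyne. The forward cycloaddition must place oxygen para to C4 and must choose the alkyne over the ring alkenes and the ketone.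

**13 from 12.** Cut: the terminal C(sp)–H bond, replaced by C–Si. A free alkyne on this acceptor would not survive the base of the ylidene-forming step. Alkoxide or fluoride would add to the acceptor or remove the ring C silyl ether, so the forward step needs a neutral, silicon-selective method.

**12 from 7 and 9 (through 10 and 11).** Cut: the C5=C6 double bond. This separates ring C as an aldehyde and leaves a butenolide with an acidic C5 methylene. Making this bond after the lactone ring lets ring C enter already silylated and never exposes that ether to hot acid. The forward condensation must give the (Z)-alkene and must use no nucleophilic amine.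

**9 from 8.** Cut: the O–Si bond. This is a one-step protection of a commercial aldehyde.

**7 from 5 and 6.** Cut: the C4–C(sp) bond. A cross-coupling partner as slim as an alkyne meets little hindrance at C4. The forward coupling must run cold enough to spare the ring A bromides and must avoid amines that displace the leaving group.

**5 from 4.** Cut: the O–S bond at C4. This turns the tricarbonyl enol into a leaving group. The demand is sulfonylation on the ring oxygen and not on the aroyl oxygen.

**4 from 1 and 2 (through 3).** Cut: the C3–C7 bond. Both pieces are commercial, and the C3=C4 bond is inside a ring from the first step, so no stereodefined acyclic tetrasubstituted alkene is ever needed. The forward acylation must end on carbon, not on oxygen.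

## Other disconnections considered

**Alternative 1:** The cut removes the C4–ring B bond and the O1–C5 bond together. The (S)-configured 2,3-allenoic acid A2 already holds C7 as its silyl ether and ring C as a benzyl group on the allene terminus. It would be coupled with the ring B iodide A3: zerovalent palladium inserts into the C–I bond, the arylpalladium iodide adds to the allene with aryl on the central carbon, and the carboxylate closes onto the π-allyl terminus. The product is butenolide A1 as a pair of C5 epimers.
- In its favour: the lactone ring and the crowded C4–aryl bond form in one convergent operation. Ring B arrives with its bromine, so no late bromination and no B/C differentiation are needed. C7 is fixed early by a carbonyl addition. On these three points it is the better plan.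
- Against it: A1 is at the wrong oxidation level, so C5–C6 must later be dehydrogenated to the (Z)-benzylidene next to a base-sensitive C7 silyloxy group. A2 is a trisubstituted allene with a stereocentre and needs a long synthesis of its own. The palladium step must pick one aryl iodide out of four aryl bromides.
- Comparison: structurally it reaches a 5-benzyl lactone where the chosen plan reaches the ylidene lactone directly. Mechanistically the catalytic cycle is as well understood as the cycloaddition, so the two are equal there. In step economy the extra oxidation and the allene synthesis should make it longer.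

**Alternative 2:** The cut is the C3=C4 double bond. The (Z)-enol A6 of the unsymmetrical 1,2-diketone joining rings B and C would be acylated on oxygen by aroylketene A7 to give enol ester A5. Its β-ketoester methylene then adds to the ring B ketone and water is lost (intramolecular Knoevenagel condensation), giving ketone A4.
- In its favour: acylketene capture followed by Knoevenagel closure is an established route to 3-aroyl-4-arylbutenolides. Every ring enters fully functionalised. A4 differs from 17 only by the ring B silyl ether, so the same reduction would finish the synthesis. In length it should be the better plan; in the end game it is the equal.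
- Against it: the electrophile is a diaryl-type ketone deactivated by a para-silyloxy group, so the bond to the most hindered carbon must form in the ring-closing step itself. A5 is an activated enol ester that can transfer its acyl group or lose its geometry under base. A6 needs its own synthesis and selective O-acylation.
- Comparison: the chosen plan installs the C4 substituent as a slender alkyne and builds outward, which is the safer course at that carbon. It pays for this with more steps and a late bromination.

**Alternative 3:** The cut is the O1–C5 bond alone. The (Z)-2-en-4-ynoic acid A9, with C7 already (S)-configured and silylated, would be treated with AgNO3. Monovalent silver activates the alkyne, the carboxylate adds anti at C5 in a 5-exo-dig closure, and protodemetalation gives the tris-silyl ether A8 with the (Z)-benzylidene set by the anti addition.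
- In its favour: the closure is mild and the alkene geometry follows from the mechanism, not from thermodynamic preference. All rings and the stereocentre are in place beforehand, and only a global desilylation remains. In end-game length and in certainty of the C7 configuration it is the better plan; in mildness it is the equal.
- Against it: the difficulty moves into A9, a tetrasubstituted alkene that must be made with the carboxyl group cis to the alkyne and three different hindered carbon substituents. The 6-endo-dig closure to a pyran-2-one competes and is favoured by an electron-rich aryl group on the alkyne, which ring C is.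
- Comparison: the chosen plan needs no stereodefined acyclic tetrasubstituted alkene, because C3=C4 is inside the tetronic acid ring from the first step. It needs three steps after its key step where A8 needs one.

Key step: step 7

Assumption: in the oxazaborolidine reduction of 17 the fully substituted butenolide carbon C3, twisted out of the carbonyl plane by its two neighbours, is taken as the larger ketone substituent and ring A as the smaller; the catalyst enantiomer is chosen to deliver the (S)-carbinol.

Abbreviations: TBS = tert-butyldimethylsilyl; DCC = N,N'-dicyclohexylcarbodiimide; DBU = 1,8-diazabicyclo[5.4.0]undec-7-ene; NBS = N-bromosuccinimide; Tf = trifluoromethanesulfonyl.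

## Route

Step 1
Reactants: 1 3,5-dibromo-4-methoxybenzoic acid; 2 tetronic acid (4-hydroxyfuran-2(5H)-one)
Product: 4 3-(3,5-dibromo-4-methoxybenzoyl)-4-hydroxyfuran-2(5H)-one, via enol ester 3 (not isolated)
Conditions: DCC (1.1 equiv), 4-(dimethylamino)pyridine (1.3 equiv), Et3N (1.1 equiv), CH2Cl2, 0 °C to rt; 1 M HCl work-up
Reagents that add atoms: none
Why: Steglich-type O-acylation of the vinylogous acid 2 should give enol ester 3, and 4-(dimethylamino)pyridine then moves the aroyl group to C3 through an N-acylpyridinium/tetronate ion pair (Fries-type O-to-C acyl migration known for tetronic acids). The strongly acidic tricarbonyl system of 4 is the driving force, and ring A has no enolisable position, so only one C-acyl product can form.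

Step 2
Reactants: 4 3-(3,5-dibromo-4-methoxybenzoyl)-4-hydroxyfuran-2(5H)-one
Product: 5 4-(3,5-dibromo-4-methoxybenzoyl)-5-oxo-2,5-dihydrofuran-3-yl trifluoromethanesulfonate
Conditions: Tf2O (1.1 equiv), iPr2NEt (1.2 equiv), CH2Cl2, −78 to −20 °C; cold aqueous work-up, used at once
Reagents that add atoms: trifluoromethanesulfonic anhydride, O=S(=O)(OS(=O)(=O)C(F)(F)F)C(F)(F)F
Why: O-Sulfonylation of a cyclic tricarbonyl enolate; the ring oxygen at C4 should react in preference to the aroyl oxygen because that product keeps both the aryl ketone and the unsaturated lactone, the same endocyclic preference that 2-aroylcyclohexane-1,3-diones show when converted to vinylogous acyl halides. The product is a vinylogous mixed anhydride, hence the cold, base-poor handling.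

Step 3
Reactants: 5 4-(3,5-dibromo-4-methoxybenzoyl)-5-oxo-2,5-dihydrofuran-3-yl trifluoromethanesulfonate; 6 trimethylsilylacetylene
Product: 7 3-(3,5-dibromo-4-methoxybenzoyl)-4-[(trimethylsilyl)ethynyl]furan-2(5H)-one
Conditions: PdCl2(PPh3)2 (3 mol %), CuI (5 mol %), iPr2NEt (2 equiv), THF, 0 °C to rt
Reagents that add atoms: none
Why: Sonogashira coupling; oxidative addition of zerovalent palladium into the doubly activated C4–O bond should be fast at or below room temperature, where the ring A bromides are inert. The hindered tertiary amine cannot displace the triflate by addition–elimination.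

Step 4
Reactants: 8 3-bromo-4-hydroxybenzaldehyde
Product: 9 3-bromo-4-(tert-butyldimethylsilyloxy)benzaldehyde
Conditions: TBSCl (1.1 equiv), imidazole (2 equiv), DMF, rt
Reagents that add atoms: tert-butyldimethylsilyl chloride, CC(C)(C)[Si](C)(C)Cl
Why: Standard silylation of a phenol; the ether masks ring C so that later only ring B carries a free, bromination-directing hydroxyl.

Step 5
Reactants: 7 3-(3,5-dibromo-4-methoxybenzoyl)-4-[(trimethylsilyl)ethynyl]furan-2(5H)-one; 9 3-bromo-4-(tert-butyldimethylsilyloxy)benzaldehyde
Product: 12 (Z)-5-[3-bromo-4-(tert-butyldimethylsilyloxy)benzylidene]-3-(3,5-dibromo-4-methoxybenzoyl)-4-[(trimethylsilyl)ethynyl]furan-2(5H)-one, via silyloxyfuran 10 (not isolated), via aldol silyl ether 11 (not isolated)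
Conditions: TBSOTf (1.5 equiv), iPr2NEt (3 equiv), CH2Cl2, −78 °C to rt; then DBU (2 equiv), rt, anhydrous
Reagents that add atoms: none
Why: Silylative vinylogous aldol condensation, known for 4-substituted and 3-aroyl-4-aryl butenolides: soft enolisation gives 2-silyloxyfuran 10, which adds through C5 to the silyl-triflate-activated aldehyde to give 11, and DBU expels silanolate by an E1cB path. The (Z)-alkene is expected as the thermodynamic product, with the aryl group on the O1 side away from the C4 substituent; the C-silyl cap keeps the alkyne inert to base.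

Step 6
Reactants: 12 (Z)-5-[3-bromo-4-(tert-butyldimethylsilyloxy)benzylidene]-3-(3,5-dibromo-4-methoxybenzoyl)-4-[(trimethylsilyl)ethynyl]furan-2(5H)-one
Product: 13 (Z)-5-[3-bromo-4-(tert-butyldimethylsilyloxy)benzylidene]-3-(3,5-dibromo-4-methoxybenzoyl)-4-ethynylfuran-2(5H)-one
Conditions: AgNO3 (0.15 equiv), acetone/H2O/CH2Cl2, rt, dark; used promptly
Reagents that add atoms: none
Why: Silver-catalysed protiodesilylation of a trimethylsilylalkyne (silver acetylide, then protonolysis by water), a neutral method that should spare aryl silyl ethers. It supplies no alkoxide or fluoride that could add to the dienyl lactone, open it, or remove the ring C silyl group.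

Step 7
Reactants: 13 (Z)-5-[3-bromo-4-(tert-butyldimethylsilyloxy)benzylidene]-3-(3,5-dibromo-4-methoxybenzoyl)-4-ethynylfuran-2(5H)-one; 14 (E)-1-methoxy-3-(trimethylsilyloxy)buta-1,3-diene
Product: 16 (Z)-5-[3-bromo-4-(tert-butyldimethylsilyloxy)benzylidene]-3-(3,5-dibromo-4-methoxybenzoyl)-4-(4-hydroxyphenyl)furan-2(5H)-one, via cycloadduct 15 (not isolated)
Conditions: 14 (3 equiv), toluene, 90 °C, sealed tube; concentrate; then 1 M HCl, THF, 0 °C
Reagents that add atoms: none
Why: The electron-rich diene 14 and the terminal alkyne of 13 should combine in a thermal normal-electron-demand [4+2] cycloaddition of the kind known for 1-alkoxy-3-silyloxybutadienes with ynones and propiolates; here the alkyne LUMO is lowered through the C4=C3 bond by the lactone carbonyl and the C3 aroyl group. Bond formation is expected to be asynchronous: the nucleophilic CH2 terminus of 14 attacks the terminal alkyne carbon (the δ-position of the doubly activated dienyl acceptor) and the methoxy-bearing terminus closes onto the internal carbon, which places oxygen para to C4 in cyclohexa-1,4-diene 15. The six-membered carbocycle is therefore closed by an intermolecular cycloaddition that forms both new ring B bonds (C1'–C6' and C2'–C3') in one operation, not by cyclisation of a chain. Dilute acid then ionises the doubly allylic methoxy group of 15, a proton is lost from the ring CH2, and hydrolysis of the aryl trimethylsilyl ether leaves the phenol of 16, with aromatisation as the driving force. No stereocentre results: the methoxy-bearing carbon of 15 is racemic and disappears on aromatisation, and the (Z)-C5=C6 bond is not involved. The step needs regioselectivity, secured by the matching polarisation of diene and alkyne, and site selectivity for the alkyne over C3=C4, C5=C6 and the C7 carbonyl, secured because the alkyne is terminal and unhindered while the alkenes are tetra- and trisubstituted and the ketone would need Lewis acid activation. The ring C tert-butyldimethylsilyl ether should tolerate brief cold dilute acid, so ring B emerges as the only free phenol.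

Step 8
Reactants: 16 (Z)-5-[3-bromo-4-(tert-butyldimethylsilyloxy)benzylidene]-3-(3,5-dibromo-4-methoxybenzoyl)-4-(4-hydroxyphenyl)furan-2(5H)-one
Product: 17 (Z)-4-(3-bromo-4-hydroxyphenyl)-5-[3-bromo-4-(tert-butyldimethylsilyloxy)benzylidene]-3-(3,5-dibromo-4-methoxybenzoyl)furan-2(5H)-one
Conditions: NBS (1.0 equiv, slow addition), MeCN, −20 to 0 °C, dark
Reagents that add atoms: N-bromosuccinimide, O=C1CCC(=O)N1Br
Why: Electrophilic aromatic bromination; the free phenol of ring B is the most electron-rich ring (ring C is a silyl ether that already has an ortho bromine, ring A is fully substituted). Its para position is blocked and its two ortho positions are equivalent, so one equivalent of NBS at low temperature should give the monobromide.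

Step 9
Reactants: 17 (Z)-4-(3-bromo-4-hydroxyphenyl)-5-[3-bromo-4-(tert-butyldimethylsilyloxy)benzylidene]-3-(3,5-dibromo-4-methoxybenzoyl)furan-2(5H)-one
Product: 18 (Z)-4-(3-bromo-4-hydroxyphenyl)-5-[3-bromo-4-(tert-butyldimethylsilyloxy)benzylidene]-3-[(S)-(3,5-dibromo-4-methoxyphenyl)(hydroxy)methyl]furan-2(5H)-one
Conditions: 2-methyl-CBS-oxazaborolidine [1-methyl-3,3-diphenyltetrahydro-1H,3H-pyrrolo[1,2-c][1,3,2]oxazaborole] (0.3 equiv, enantiomer giving the (S)-carbinol), BH3·SMe2 (2.2 equiv), THF, −20 °C; then MeOH
Reagents that add atoms: none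
Why: Corey–Bakshi–Shibata reduction; the ketone should bind to the ring boron through the lone pair remote from the bulkier, twisted butenolide C3, and hydride transfer from the nitrogen-bound borane through a six-membered transition state then reaches the face that gives the (S)-carbinol with the appropriate catalyst enantiomer. The first equivalent of borane is consumed by the phenol as an aryloxyborane; the lactone, the alkenes and the aryl bromides should not be reduced at −20 °C.

Step 10
Reactants: 18 (Z)-4-(3-bromo-4-hydroxyphenyl)-5-[3-bromo-4-(tert-butyldimethylsilyloxy)benzylidene]-3-[(S)-(3,5-dibromo-4-methoxyphenyl)(hydroxy)methyl]furan-2(5H)-one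
Product: 19 (Z)-4-(3-bromo-4-hydroxyphenyl)-5-(3-bromo-4-hydroxybenzylidene)-3-[(S)-(3,5-dibromo-4-methoxyphenyl)(hydroxy)methyl]furan-2(5H)-one (CID71459453)
Conditions: Bu4NF (1.2 equiv), AcOH (1.5 equiv), THF, 0 °C
Reagents that add atoms: none
Why: Fluoride cleaves the aryl O–Si bond, and acetic acid buffers the phenoxides so that the base-sensitive (Z)-ylidene butenolide and the ionisable C7 carbinol meet neither strong base nor strong acid. The C7 configuration is not touched.

## Compound list

1 | 3,5-dibromo-4-methoxybenzoic acid | COc1c(Br)cc(C(=O)O)cc1Br | starting material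
2 | tetronic acid (4-hydroxyfuran-2(5H)-one) | O=C1C=C(O)CO1 | starting material
3 | 5-oxo-2,5-dihydrofuran-3-yl 3,5-dibromo-4-methoxybenzoate | COc1c(Br)cc(C(=O)OC2=CC(=O)OC2)cc1Br | intermediate (not isolated)
4 | 3-(3,5-dibromo-4-methoxybenzoyl)-4-hydroxyfuran-2(5H)-one, drawn as the 4-hydroxy tautomer | COc1c(Br)cc(C(=O)C2=C(O)COC2=O)cc1Br | intermediate
5 | 4-(3,5-dibromo-4-methoxybenzoyl)-5-oxo-2,5-dihydrofuran-3-yl trifluoromethanesulfonate | COc1c(Br)cc(C(=O)C2=C(OS(=O)(=O)C(F)(F)F)COC2=O)cc1Br | intermediate
6 | trimethylsilylacetylene | C#C[Si](C)(C)C | starting material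
7 | 3-(3,5-dibromo-4-methoxybenzoyl)-4-[(trimethylsilyl)ethynyl]furan-2(5H)-one | COc1c(Br)cc(C(=O)C2=C(C#C[Si](C)(C)C)COC2=O)cc1Br | intermediate
8 | 3-bromo-4-hydroxybenzaldehyde | O=Cc1ccc(O)c(Br)c1 | starting material
9 | 3-bromo-4-(tert-butyldimethylsilyloxy)benzaldehyde | O=Cc1ccc(O[Si](C)(C)C(C)(C)C)c(Br)c1 | intermediate
10 | [2-(tert-butyldimethylsilyloxy)-4-[(trimethylsilyl)ethynyl]furan-3-yl](3,5-dibromo-4-methoxyphenyl)methanone | COc1c(Br)cc(C(=O)c2c(C#C[Si](C)(C)C)coc2O[Si](C)(C)C(C)(C)C)cc1Br | intermediate (not isolated)
11 | 5-{[3-bromo-4-(tert-butyldimethylsilyloxy)phenyl](tert-butyldimethylsilyloxy)methyl}-3-(3,5-dibromo-4-methoxybenzoyl)-4-[(trimethylsilyl)ethynyl]furan-2(5H)-one, racemic mixture of diastereomers | COc1c(Br)cc(C(=O)C2=C(C#C[Si](C)(C)C)C(C(O[Si](C)(C)C(C)(C)C)c3ccc(O[Si](C)(C)C(C)(C)C)c(Br)c3)OC2=O)cc1Br | intermediate (not isolated)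
12 | (Z)-5-[3-bromo-4-(tert-butyldimethylsilyloxy)benzylidene]-3-(3,5-dibromo-4-methoxybenzoyl)-4-[(trimethylsilyl)ethynyl]furan-2(5H)-one | COc1c(Br)cc(C(=O)C2=C(C#C[Si](C)(C)C)/C(=C/c3ccc(O[Si](C)(C)C(C)(C)C)c(Br)c3)OC2=O)cc1Br | intermediate
13 | (Z)-5-[3-bromo-4-(tert-butyldimethylsilyloxy)benzylidene]-3-(3,5-dibromo-4-methoxybenzoyl)-4-ethynylfuran-2(5H)-one | COc1c(Br)cc(C(=O)C2=C(C#C)/C(=C/c3ccc(O[Si](C)(C)C(C)(C)C)c(Br)c3)OC2=O)cc1Br | intermediate (key-step precursor)
14 | (E)-1-methoxy-3-(trimethylsilyloxy)buta-1,3-diene | CO/C=C/C(=C)O[Si](C)(C)C | starting material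
15 | (Z)-5-[3-bromo-4-(tert-butyldimethylsilyloxy)benzylidene]-3-(3,5-dibromo-4-methoxybenzoyl)-4-[6-methoxy-4-(trimethylsilyloxy)cyclohexa-1,4-dien-1-yl]furan-2(5H)-one, racemic at the methoxy carbon | COc1c(Br)cc(C(=O)C2=C(C3=CCC(O[Si](C)(C)C)=CC3OC)/C(=C/c3ccc(O[Si](C)(C)C(C)(C)C)c(Br)c3)OC2=O)cc1Br | intermediate (not isolated)
16 | (Z)-5-[3-bromo-4-(tert-butyldimethylsilyloxy)benzylidene]-3-(3,5-dibromo-4-methoxybenzoyl)-4-(4-hydroxyphenyl)furan-2(5H)-one | COc1c(Br)cc(C(=O)C2=C(c3ccc(O)cc3)/C(=C/c3ccc(O[Si](C)(C)C(C)(C)C)c(Br)c3)OC2=O)cc1Br | intermediate (key-step product)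
17 | (Z)-4-(3-bromo-4-hydroxyphenyl)-5-[3-bromo-4-(tert-butyldimethylsilyloxy)benzylidene]-3-(3,5-dibromo-4-methoxybenzoyl)furan-2(5H)-one | COc1c(Br)cc(C(=O)C2=C(c3ccc(O)c(Br)c3)/C(=C/c3ccc(O[Si](C)(C)C(C)(C)C)c(Br)c3)OC2=O)cc1Br | intermediate
18 | (Z)-4-(3-bromo-4-hydroxyphenyl)-5-[3-bromo-4-(tert-butyldimethylsilyloxy)benzylidene]-3-[(S)-(3,5-dibromo-4-methoxyphenyl)(hydroxy)methyl]furan-2(5H)-one | COc1c(Br)cc([C@H](O)C2=C(c3ccc(O)c(Br)c3)/C(=C/c3ccc(O[Si](C)(C)C(C)(C)C)c(Br)c3)OC2=O)cc1Br | intermediate
19 | (Z)-4-(3-bromo-4-hydroxyphenyl)-5-(3-bromo-4-hydroxybenzylidene)-3-[(S)-(3,5-dibromo-4-methoxyphenyl)(hydroxy)methyl]furan-2(5H)-one | COc1c(Br)cc([C@H](O)C2=C(c3ccc(O)c(Br)c3)/C(=C/c3ccc(O)c(Br)c3)OC2=O)cc1Br | target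

## Step count and least certain steps

Total: 10 steps. Longest linear sequence: 9 steps (steps 1, 2, 3, 5, 6, 7, 8, 9, 10, from 1 and 2); step 4 is a one-step side branch.

**Step 7 (key step).** The alkyne is activated only through the C4=C3 bond, so the most likely failure is loss of site selectivity or of the substrate: open-chain conjugate addition of the silyl enol ether without ring closure, cycloaddition at the more electron-poor C3=C4 bond, or thermal oligomerisation of the ethynyl dienyl lactone faster than the bimolecular cycloaddition. The fallback attaches ring B whole by cross-coupling and sets out from 5. Suzuki–Miyaura coupling of 5 with 4-hydroxyphenylboronic acid (Pd(PPh3)4, anhydrous K3PO4, THF, rt) should give 3-(3,5-dibromo-4-methoxybenzoyl)-4-(4-hydroxyphenyl)furan-2(5H)-one F1. NBS bromination ortho to its only phenol gives 4-(3-bromo-4-hydroxyphenyl)-3-(3,5-dibromo-4-methoxybenzoyl)furan-2(5H)-one F2. Silylative vinylogous aldol condensation of F2 with 9 (excess TBSOTf/iPr2NEt, which also silylates the phenol, then DBU) gives the bis-silyl ketone (Z)-4-[3-bromo-4-(tert-butyldimethylsilyloxy)phenyl]-5-[3-bromo-4-(tert-butyldimethylsilyloxy)benzylidene]-3-(3,5-dibromo-4-methoxybenzoyl)furan-2(5H)-one F3. Reduction as in step 9 gives the (S)-carbinol bis-silyl ether F4, and Bu4NF/AcOH brings the sequence back to the route at 19.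

**Step 2.** Sulfonylation may go to the aroyl oxygen instead of the ring oxygen, and the very electrophilic triflate may be lost by hydrolysis or aminolysis during isolation and in step 3. The fallback replaces O-sulfonylation by deoxygenative halogenation and sets out from 4. Oxalyl bromide with catalytic N,N-dimethylformamide in CH2Cl2 should give the vinylogous acyl bromide 4-bromo-3-(3,5-dibromo-4-methoxybenzoyl)furan-2(5H)-one F5, which can be chromatographed and characterised before use. Sonogashira coupling of F5 with 6 under the step 3 conditions comes back at 7.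

**Step 9.** Facial selectivity may be poor, because both ketone substituents are sp2 carbons and the catalyst must discriminate by twist and bulk alone; uncatalysed reduction by the aryloxyborane would erode selectivity further. The sense would be checked by MTPA ester analysis. The fallback gives up asymmetric induction for resolution and sets out from 17. Luche reduction (NaBH4, CeCl3·7H2O, MeOH/THF, −40 °C) should give the racemic carbinol (Z)-4-(3-bromo-4-hydroxyphenyl)-5-[3-bromo-4-(tert-butyldimethylsilyloxy)benzylidene]-3-[(3,5-dibromo-4-methoxyphenyl)(hydroxy)methyl]furan-2(5H)-one F6. Preparative chromatography on a chiral stationary phase then delivers 18, and the other half of F6 is returned to 17 by MnO2 oxidation.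

**Step 8.** The first bromine deactivates the phenol only weakly, so over-bromination to a 3,5-dibromo-4-hydroxyphenyl ring, or attack at the enol-ether-like C5=C6 bond, may compete. The fallback carries the bromine in the diene and sets out from 13. (Z)-3-Bromo-4-methoxybut-3-en-2-one F7 (bromination and dehydrobromination of 4-methoxybut-3-en-2-one) is silylated with Me3SiOTf/Et3N to (1Z)-2-bromo-1-methoxy-3-(trimethylsilyloxy)buta-1,3-diene F8. Cycloaddition of F8 with 13 as in step 7 gives the 5-bromo-6-methoxy-4-(trimethylsilyloxy)cyclohexa-1,4-dien-1-yl cycloadduct F9, and acid aromatisation comes back at 17, the bromine sitting on the diene carbon next to the oxygen-bearing one.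

**Step 6.** Protiodesilylation may be slow on so electron-poor an alkyne, and prolonged exposure invites hydration of the alkyne or loss of the ring C silyl ether. The fallback accepts global desilylation and sets out from 12. Bu4NF/AcOH (THF, −20 °C) should remove both silyl groups to give (Z)-5-(3-bromo-4-hydroxybenzylidene)-3-(3,5-dibromo-4-methoxybenzoyl)-4-ethynylfuran-2(5H)-one F10, and re-silylation of the phenol (TBSCl, imidazole, CH2Cl2) comes back at 13.

**Step 1.** The aroyl group may stop at the enol ester, since O-to-C migration is slower for aroyl than for alkanoyl groups, or the activated acid may rearrange to the N-acylurea. The fallback builds the tricarbonyl ring by a Lacey–Dieckmann sequence and sets out from 1. DCC/4-(dimethylamino)pyridine coupling of 1 with Meldrum's acid gives 5-[(3,5-dibromo-4-methoxyphenyl)(hydroxy)methylidene]-2,2-dimethyl-1,3-dioxane-4,6-dione F11. Heating F11 with methyl glycolate in toluene gives methyl 2-{[3-(3,5-dibromo-4-methoxyphenyl)-3-oxopropanoyl]oxy}acetate F12, and KOtBu in tBuOH/THF closes the ring to come back at 4.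

## Further compounds

F1 | step 7 | 3-(3,5-dibromo-4-methoxybenzoyl)-4-(4-hydroxyphenyl)furan-2(5H)-one | COc1c(Br)cc(C(=O)C2=C(c3ccc(O)cc3)COC2=O)cc1Br
F2 | step 7 | 4-(3-bromo-4-hydroxyphenyl)-3-(3,5-dibromo-4-methoxybenzoyl)furan-2(5H)-one | COc1c(Br)cc(C(=O)C2=C(c3ccc(O)c(Br)c3)COC2=O)cc1Br
F3 | step 7 | (Z)-4-[3-bromo-4-(tert-butyldimethylsilyloxy)phenyl]-5-[3-bromo-4-(tert-butyldimethylsilyloxy)benzylidene]-3-(3,5-dibromo-4-methoxybenzoyl)furan-2(5H)-one | COc1c(Br)cc(C(=O)C2=C(c3ccc(O[Si](C)(C)C(C)(C)C)c(Br)c3)/C(=C/c3ccc(O[Si](C)(C)C(C)(C)C)c(Br)c3)OC2=O)cc1Br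
F4 | step 7 | (Z)-4-[3-bromo-4-(tert-butyldimethylsilyloxy)phenyl]-5-[3-bromo-4-(tert-butyldimethylsilyloxy)benzylidene]-3-[(S)-(3,5-dibromo-4-methoxyphenyl)(hydroxy)methyl]furan-2(5H)-one | COc1c(Br)cc([C@H](O)C2=C(c3ccc(O[Si](C)(C)C(C)(C)C)c(Br)c3)/C(=C/c3ccc(O[Si](C)(C)C(C)(C)C)c(Br)c3)OC2=O)cc1Br
F5 | step 2 | 4-bromo-3-(3,5-dibromo-4-methoxybenzoyl)furan-2(5H)-one | COc1c(Br)cc(C(=O)C2=C(Br)COC2=O)cc1Br
F6 | step 9 | racemic (Z)-4-(3-bromo-4-hydroxyphenyl)-5-[3-bromo-4-(tert-butyldimethylsilyloxy)benzylidene]-3-[(3,5-dibromo-4-methoxyphenyl)(hydroxy)methyl]furan-2(5H)-one | COc1c(Br)cc(C(O)C2=C(c3ccc(O)c(Br)c3)/C(=C/c3ccc(O[Si](C)(C)C(C)(C)C)c(Br)c3)OC2=O)cc1Br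
F7 | step 8 | (Z)-3-bromo-4-methoxybut-3-en-2-one | CC(=O)/C(Br)=C/OC
F8 | step 8 | (1Z)-2-bromo-1-methoxy-3-(trimethylsilyloxy)buta-1,3-diene | CO/C=C(\Br)C(=C)O[Si](C)(C)C
F9 | step 8 | (Z)-4-[5-bromo-6-methoxy-4-(trimethylsilyloxy)cyclohexa-1,4-dien-1-yl]-5-[3-bromo-4-(tert-butyldimethylsilyloxy)benzylidene]-3-(3,5-dibromo-4-methoxybenzoyl)furan-2(5H)-one, racemic at the methoxy carbon | COc1c(Br)cc(C(=O)C2=C(C3=CCC(O[Si](C)(C)C)=C(Br)C3OC)/C(=C/c3ccc(O[Si](C)(C)C(C)(C)C)c(Br)c3)OC2=O)cc1Br
F10 | step 6 | (Z)-5-(3-bromo-4-hydroxybenzylidene)-3-(3,5-dibromo-4-methoxybenzoyl)-4-ethynylfuran-2(5H)-one | COc1c(Br)cc(C(=O)C2=C(C#C)/C(=C/c3ccc(O)c(Br)c3)OC2=O)cc1Br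
F11 | step 1 | 5-[(3,5-dibromo-4-methoxyphenyl)(hydroxy)methylidene]-2,2-dimethyl-1,3-dioxane-4,6-dione | COc1c(Br)cc(C(O)=C2C(=O)OC(C)(C)OC2=O)cc1Br
F12 | step 1 | methyl 2-{[3-(3,5-dibromo-4-methoxyphenyl)-3-oxopropanoyl]oxy}acetate | COC(=O)COC(=O)CC(=O)c1cc(Br)c(OC)c(Br)c1
A1 | alternative 1 | 5-[3-bromo-4-(tert-butyldimethylsilyloxy)benzyl]-4-[3-bromo-4-(tert-butyldimethylsilyloxy)phenyl]-3-[(S)-(tert-butyldimethylsilyloxy)(3,5-dibromo-4-methoxyphenyl)methyl]furan-2(5H)-one, C5 epimers | COc1c(Br)cc([C@H](O[Si](C)(C)C(C)(C)C)C2=C(c3ccc(O[Si](C)(C)C(C)(C)C)c(Br)c3)C(Cc3ccc(O[Si](C)(C)C(C)(C)C)c(Br)c3)OC2=O)cc1Br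
A2 | alternative 1 | 5-[3-bromo-4-(tert-butyldimethylsilyloxy)phenyl]-2-[(S)-(tert-butyldimethylsilyloxy)(3,5-dibromo-4-methoxyphenyl)methyl]penta-2,3-dienoic acid, allene axis unspecified | COc1c(Br)cc([C@H](O[Si](C)(C)C(C)(C)C)C(C(=O)O)=C=CCc2ccc(O[Si](C)(C)C(C)(C)C)c(Br)c2)cc1Br
A3 | alternative 1 | (2-bromo-4-iodophenoxy)(tert-butyl)dimethylsilane | CC(C)(C)[Si](C)(C)Oc1ccc(I)cc1Br
A4 | alternative 2 | (Z)-4-[3-bromo-4-(tert-butyldimethylsilyloxy)phenyl]-5-[3-bromo-4-(tert-butyldimethylsilyloxy)benzylidene]-3-(3,5-dibromo-4-methoxybenzoyl)furan-2(5H)-one | COc1c(Br)cc(C(=O)C2=C(c3ccc(O[Si](C)(C)C(C)(C)C)c(Br)c3)/C(=C/c3ccc(O[Si](C)(C)C(C)(C)C)c(Br)c3)OC2=O)cc1Br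
A5 | alternative 2 | (Z)-1,3-bis[3-bromo-4-(tert-butyldimethylsilyloxy)phenyl]-3-oxoprop-1-en-2-yl 3-(3,5-dibromo-4-methoxyphenyl)-3-oxopropanoate | COc1c(Br)cc(C(=O)CC(=O)O/C(=C\c2ccc(O[Si](C)(C)C(C)(C)C)c(Br)c2)C(=O)c2ccc(O[Si](C)(C)C(C)(C)C)c(Br)c2)cc1Br
A6 | alternative 2 | (Z)-1,3-bis[3-bromo-4-(tert-butyldimethylsilyloxy)phenyl]-2-hydroxyprop-2-en-1-one | O=C(c1ccc(O[Si](C)(C)C(C)(C)C)c(Br)c1)/C(O)=C/c1ccc(O[Si](C)(C)C(C)(C)C)c(Br)c1
A7 | alternative 2 | (3,5-dibromo-4-methoxybenzoyl)ketene | COc1c(Br)cc(C(=O)C=C=O)cc1Br
A8 | alternative 3 | (Z)-4-[3-bromo-4-(tert-butyldimethylsilyloxy)phenyl]-5-[3-bromo-4-(tert-butyldimethylsilyloxy)benzylidene]-3-[(S)-(tert-butyldimethylsilyloxy)(3,5-dibromo-4-methoxyphenyl)methyl]furan-2(5H)-one | COc1c(Br)cc([C@H](O[Si](C)(C)C(C)(C)C)C2=C(c3ccc(O[Si](C)(C)C(C)(C)C)c(Br)c3)/C(=C/c3ccc(O[Si](C)(C)C(C)(C)C)c(Br)c3)OC2=O)cc1Br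
A9 | alternative 3 | (Z)-3,5-bis[3-bromo-4-(tert-butyldimethylsilyloxy)phenyl]-2-[(S)-(tert-butyldimethylsilyloxy)(3,5-dibromo-4-methoxyphenyl)methyl]pent-2-en-4-ynoic acid | COc1c(Br)cc([C@H](O[Si](C)(C)C(C)(C)C)/C(C(=O)O)=C(/C#Cc2ccc(O[Si](C)(C)C(C)(C)C)c(Br)c2)c2ccc(O[Si](C)(C)C(C)(C)C)c(Br)c2)cc1Br
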